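Over-reaction product cannot appear in this scheme except from target, and target cannot appear except where first nucleophile catches the intermediate, so the question is about a race.

| flask | substrate | first nucleophile | second nucleophile | protic impurity | time | remark |
|---|---|---|---|---|---|---|
| zeta | 0.10 M | 0.120 M | 0.0950 M | 2.00 mM | 30 min | everything together at the start |
| gamma | 0.10 M (fed, over 12 min) | 0.120 M | 0.0950 M | 2.00 mM | 30 min | all else is in the flask from the start; the feed brings no volume worth counting |
| beta | 0.10 M | 0.120 M (fed, over 12 min) | 0.0950 M | 2.00 mM | 30 min | all else is in the flask from the start; the feed brings no volume worth counting |

    substrate ⇌ intermediate (K1 = 0.017, k1 = 0.013 /s)
    first nucleophile + intermediate → target (k2 = 1.1 /M/s)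
    second nucleophile + intermediate → other capture product (k3 = 0.72 /M/s)
    target → over-reaction product (k4 = 0.0060 /s)
    2 first nucleophile → self-condensation product (k5 = 0.017 /M/s)
    first nucleophile + protic impurity → quenched reagent (k6 = 0.31 /M/s)

- a doubled species enters its step squared and goes two at a time
- run time (zeta): 30 min

* the flask with the highest amount of over-reaction product, in percent of the substrate charged ("all alike" if they lie within 1.5 percentage points) (zeta / gamma / beta / all alike)
* final over-reaction product, as a percentage of the substrate charged, in zeta
* final over-reaction product, as a percentage of the substrate charged, in gamma
* final over-reaction product, as a percentage of the substrate charged, in beta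

At the board, then. The intermediate has two takers, and the part going to target is first nucleophile's capture rate over the sum of both capture rates. The symmetric case gives the zero of the scale. With second nucleophile at its charge, the two captures run equally when first nucleophile stands at the selectivity factor's inverse, 0.655, times that charge: 0.0622 M, the even level. There the share is 0.5, and in general the share is the amount of first nucleophile over that amount plus the even level. At the charge of 0.120 M it is 65.9%. Target's half-life by step 4 alone, 1.9 min, is far shorter than the run of 30 min, so over-reaction product should count nearly what the race gave target.

Now two chemists disagree. The first says the charges are equal in the three flasks, so the share is 65.9% in each and the flasks differ by less than the margin. The second says first nucleophile consumes itself. By self-condensation alone its first half-life at charge is 4.08 min, and it reaches the even level after 3.80 min, which is sooner than the feed's 12 min. By then gamma has received 31.7% of its substrate, and the rest enters a race that first nucleophile is losing. I side with the second chemist and commit to gamma lowest, though my reckoning gives that order and no figure.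

The forecast takes the same side and names zeta: 38% there (35.5% to 40.5%), 24.5% in gamma (22% to 27%) and 35% in beta (32.5% to 37.5%), saying of gamma that “substrate arrives after” first nucleophile has decayed.

The flasks give 38.4% in zeta, 24.5% in gamma and 35.5% in beta, so zeta stands highest and the second chemist wins, with each figure inside its forecast range. The first chemist's claim of flasks within the margin comes true for one pair: beta dosed over 3.60 min reaches 38.1%, a gap to zeta of 0.30 percentage points against the margin of 1.5 points. Zeta's mean first nucleophile over its first 12 min was 0.0451 M, below the even level, which gives a share of 42.0%. Zeta's finished captures show 45.1%, which is less than the first chemist's 65.9%.

Take the neighbour of gamma charged with 0.024 M of second nucleophile. Its even level is 0.01571 M, and gamma's finished captures read as a first nucleophile level of 0.0315 M, so carrying that level over gives a share of 66.7%. The neighbour's computed captures show 65.5%, with over-reaction product at 29.5% and other capture product at 16.0%, while 52.7% of the charge is still substrate.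

The constants were set for the occasion, and the outcome is calculated.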